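The way in is slowness: between 0.200 h and 0.500 h, substrate in Sunday's flask fell at a fractional rate of 0.581 h⁻¹.

the same everywhere: substrate 0.10 M

|  | remark | time |
|---|---|---|
| Sunday's | the very flask that is asked about, followed so far |  |
| flask |  | 12 h |

Sunday's run (percent of the substrate charged)

| time / h | intermediate / % | target / % | substrate / % |
|---|---|---|---|
| 0.100 | 15.7 | 0.7 | 83.8 |
| 0.200 | 21.2 | 2.3 | 75.0 |
| 0.500 | 23.6 | 4.8 | 63.0 |
| 1.00 | 18.8 | 7.7 | 48.6 |
| 2.00 | 11.2 | 7.5 | 28.0 |
| 5.00 | 2.1 | 8.0 | 5.6 |

(scatter of a reading: 0.5 percentage points)

- percent here means substrate units held: one side product counts as two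
- the analysis behind the earlier runs scatters by 0.5 percentage points, standard deviation
- reactions considered so far: substrate + target -> side product; substrate <-> intermediate; intermediate -> target

- the best time, 12 h at the latest, for intermediate
- the amount of intermediate, in percent of the substrate charged, at that time
- the first time at which intermediate reaches 17%, in the same percent

Intermediate over substrate, with the readings at 1.00 h and 2.00 h summed, reads 0.392, and this held ratio is the quantity to carry. For the best time to lie late, the ratio would have to climb as fast as substrate falls, but between 1.00 h and 5.00 h substrate fell by a factor of 8.68 while the ratio went from 0.387 to 0.375, so the maximum is to be sought before 1.00 h.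

Early intermediate is the held ratio times substrate, less a correction: the share of that ratio not yet reached. This share, 27.8% at 0.200 h, implies a closing rate of 6.40 h⁻¹, faster than the fall of substrate. My reckoning puts the maximum where the shrinking share just offsets that fall, at a share of 8.32%, which gives 0.389 h and 24.1%. A straight line between the first two readings reaches 17% at about 0.124 h.

The forecast gave 0.38 h, 24% and 0.118 h, the last from a “saturating curve through the first points”. The flask gives 0.388 h, 24.1% and 0.121 h.

    substrate + target → side product (k = 0.0140 M⁻¹ s⁻¹)
    substrate ⇌ intermediate (K = 0.430, k = 6.30 × 10⁻⁴ s⁻¹)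
    intermediate → target (k = 2.70 × 10⁻⁴ s⁻¹)

At 0.258 h in this flask, intermediate falls back to substrate 5.4 times as fast as it goes on to target, the mark of a pre-equilibrium. The held ratio times the substrate at 1.20 h gives 16.9% intermediate against 17.1% in the flask, and in the neighbour flask read at 3.0 h, its 16.1% of substrate gives 6.30% against 6.40%.

The data were computed for substances that don't exist, noise included.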